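**Assumption:** "geranyl" below means (2E)-3,7-dimethylocta-2,6-dien-1-yl; the target is read as (2S)-6-geranyl-5,7,3'-trihydroxy-4'-methoxyflavanone, and 3,5-bis(benzyloxy)phenol, geranyl bromide and isovanillin are taken as cheap catalogue chemicals.

**Retrosynthetic overview**
1. Target 19 comes from the (2S)-tris-MOM flavanone 18 by removing three MOM ethers; 18 comes from racemate 17 by kinetic resolution (asymmetric transfer hydrogenation).
2. Ring C is the only ring built (rings A and B are bought as arenes). It closes by oxa-Michael addition of 2'-hydroxychalcone 16 through its one free phenol, which fixes the 6-geranyl pattern.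
3. The key C–C bond (C2–C3) comes from an intermolecular Claisen–Schmidt aldol condensation of acetophenone 12 (ring A fragment) with aldehyde 14 (ring B fragment, from isovanillin).
4. 12 comes from phenol 8 by ortho-formylation, MeMgBr addition and oxidation; 8 comes from directed ortho-lithiation/geranylation between the two MOM ethers of the TIPS-differentiated phloroglucinol 4, made from 3,5-bis(benzyloxy)phenol.

**Route**

Step 1
Reactants: 1 3,5-bis(benzyloxy)phenol
Product: 2 [3,5-bis(benzyloxy)phenoxy]triisopropylsilane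
Conditions: TIPSCl, imidazole, DMF, 0 °C to rt
Reagents that add atoms: chlorotriisopropylsilane (TIPSCl), CC(C)[Si](Cl)(C(C)C)C(C)C
Why: Silyl ether formation at the only free phenol installs a bulky, non-coordinating group that later blocks its neighbouring positions and marks the oxygen that becomes O1 of ring C.

Step 2
Reactants: 2 [3,5-bis(benzyloxy)phenoxy]triisopropylsilane
Product: 3 5-(triisopropylsilyloxy)benzene-1,3-diol
Conditions: H2 (1 atm), 10% Pd/C, EtOAc/EtOH, rt
Reagents that add atoms: none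
Why: Hydrogenolysis cleaves both benzyl ethers while the aryl silyl ether is inert, and it is done before any alkene is present.

Step 3
Reactants: 3 5-(triisopropylsilyloxy)benzene-1,3-diol
Product: 4 [3,5-bis(methoxymethoxy)phenoxy]triisopropylsilane
Conditions: MOMCl, i-Pr2NEt, CH2Cl2, 0 °C to rt
Reagents that add atoms: chloromethyl methyl ether (MOMCl), COCCl
Why: O-alkylation of both phenols gives the two MOM ethers that serve as directing groups for lithiation and as the protecting groups of the future 5- and 7-hydroxyls.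

Step 4
Reactants: 4 [3,5-bis(methoxymethoxy)phenoxy]triisopropylsilane; 5 geranyl bromide
Product: 7 [4-geranyl-3,5-bis(methoxymethoxy)phenoxy]triisopropylsilane, via aryllithium 6 (not isolated)
Conditions: n-BuLi, THF, 0 °C, 1 h; then CuI (10 mol %), 5, −78 °C to rt
Reagents that add atoms: none
Why: Directed ortho-metalation occurs at the carbon between the two cooperating MOM ethers (OTIPS neither directs nor tolerates lithiation beside it), and copper-catalysed SN2 alkylation with the primary allylic bromide keeps the (E)-alkene of the geranyl unit.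

Step 5
Reactants: 7 [4-geranyl-3,5-bis(methoxymethoxy)phenoxy]triisopropylsilane
Product: 8 4-geranyl-3,5-bis(methoxymethoxy)phenol
Conditions: TBAF, THF, 0 °C; aq NH4Cl
Reagents that add atoms: none
Why: Fluoride-mediated desilylation frees only the phenol para to the geranyl group and leaves MOM ethers and alkenes untouched; the product is symmetric, so its two ortho positions are equivalent.

Step 6
Reactants: 8 4-geranyl-3,5-bis(methoxymethoxy)phenol
Product: 10 3-geranyl-6-hydroxy-2,4-bis(methoxymethoxy)benzaldehyde, via hydroxymethylphenol 9 (not isolated)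
Conditions: MgCl2, Et3N, (CH2O)n, MeCN, reflux
Reagents that add atoms: paraformaldehyde (formaldehyde), C=O
Why: In this Casnati–Skattebøl ortho-formylation the magnesium phenoxide delivers formaldehyde only ortho to the phenol, and a second formaldehyde oxidises the hydroxymethyl intermediate 9 by hydride transfer in a basic medium that MOM ethers and alkenes tolerate.

Step 7
Reactants: 10 3-geranyl-6-hydroxy-2,4-bis(methoxymethoxy)benzaldehyde
Product: 11 (±)-1-[3-geranyl-6-hydroxy-2,4-bis(methoxymethoxy)phenyl]ethan-1-ol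
Conditions: MeMgBr (3 equiv), THF, 0 °C to rt; aq NH4Cl
Reagents that add atoms: methylmagnesium bromide, C[Mg]Br
Why: Grignard addition (after deprotonation of the phenol by the first equivalent) gives the secondary benzylic alcohol, whose racemic carbinol centre is destroyed in the next step.

Step 8
Reactants: 11 (±)-1-[3-geranyl-6-hydroxy-2,4-bis(methoxymethoxy)phenyl]ethan-1-ol
Product: 12 1-[3-geranyl-6-hydroxy-2,4-bis(methoxymethoxy)phenyl]ethan-1-one
Conditions: MnO2 (activated, excess), CH2Cl2, rt
Reagents that add atoms: none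
Why: MnO2 oxidises the electron-rich benzylic alcohol selectively to the ortho-hydroxyacetophenone without touching the trisubstituted alkenes or acetals.

Step 9
Reactants: 13 isovanillin (3-hydroxy-4-methoxybenzaldehyde)
Product: 14 4-methoxy-3-(methoxymethoxy)benzaldehyde
Conditions: MOMCl, i-Pr2NEt, CH2Cl2, 0 °C to rt
Reagents that add atoms: chloromethyl methyl ether (MOMCl), COCCl
Why: O-alkylation masks the phenol so that the aldehyde does not become an unreactive phenoxide in the basic aldol step.

Step 10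
Reactants: 12 1-[3-geranyl-6-hydroxy-2,4-bis(methoxymethoxy)phenyl]ethan-1-one; 14 4-methoxy-3-(methoxymethoxy)benzaldehyde
Product: 16 (2E)-1-[3-geranyl-6-hydroxy-2,4-bis(methoxymethoxy)phenyl]-3-[4-methoxy-3-(methoxymethoxy)phenyl]prop-2-en-1-one, via aldol adduct 15 (not isolated)
Conditions: KOH, EtOH/H2O, rt, 36 h; aq NH4Cl
Reagents that add atoms: none
Why: In this Claisen–Schmidt (crossed aldol) condensation the enolate of methyl ketone 12 adds to the non-enolisable aldehyde 14 and the aldol 15 loses water by E1cB to the conjugated (E)-enone, forming the C2–C3 bond of the flavanone with no stereocentre left.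

Step 11
Reactants: 16 (2E)-1-[3-geranyl-6-hydroxy-2,4-bis(methoxymethoxy)phenyl]-3-[4-methoxy-3-(methoxymethoxy)phenyl]prop-2-en-1-one
Product: 17 (±)-6-geranyl-2-[4-methoxy-3-(methoxymethoxy)phenyl]-5,7-bis(methoxymethoxy)-2,3-dihydro-4H-chromen-4-one
Conditions: NaOAc, EtOH, reflux
Reagents that add atoms: none
Why: Base-mediated intramolecular oxa-Michael addition (chalcone–flavanone isomerisation) closes ring C through the only free phenol, which sits next to the unsubstituted ring carbon, so the 6-geranyl and not the 8-geranyl flavanone forms; C2 is created here as a racemate and resolved in step 12.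

Step 12
Reactants: 17 (±)-6-geranyl-2-[4-methoxy-3-(methoxymethoxy)phenyl]-5,7-bis(methoxymethoxy)-2,3-dihydro-4H-chromen-4-one
Product: 18 (2S)-6-geranyl-2-[4-methoxy-3-(methoxymethoxy)phenyl]-5,7-bis(methoxymethoxy)-2,3-dihydro-4H-chromen-4-one
Conditions: Cp*RhCl[(R,R)-TsDPEN] (2 mol %), HCO2H/Et3N (5:2), EtOAc, rt, stopped at about 55% conversion; chromatography
Reagents that add atoms: none
Why: In this kinetic resolution by Noyori-type asymmetric transfer hydrogenation the (R,R)-catalyst, which by its usual sense of induction forms (4R)-benzylic carbinols, rapidly reduces the matched (2R)-ketone (hydride anti to the 2-aryl group, giving the cis-(2R,4R)-flavan-4-ol) and leaves the (2S)-ketone 18 in high ee, which is the C2 configuration of the target.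

Step 13
Reactants: 18 (2S)-6-geranyl-2-[4-methoxy-3-(methoxymethoxy)phenyl]-5,7-bis(methoxymethoxy)-2,3-dihydro-4H-chromen-4-one
Product: 19 (2S)-6-geranyl-5,7-dihydroxy-2-(3-hydroxy-4-methoxyphenyl)-2,3-dihydro-4H-chromen-4-one
Conditions: HCl (3 M aq)/MeOH, 40 °C, monitored and stopped at full conversion
Reagents that add atoms: none
Why: Acid-catalysed acetal exchange with methanol removes all three MOM ethers under conditions brief and mild enough to spare the geranyl alkenes and the acid-stable C2 centre (flavanones epimerise under base, not under dilute acid).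

**Compound list**
1 | 3,5-bis(benzyloxy)phenol | Oc1cc(OCc2ccccc2)cc(OCc2ccccc2)c1 | starting material
2 | [3,5-bis(benzyloxy)phenoxy]triisopropylsilane | CC(C)[Si](Oc1cc(OCc2ccccc2)cc(OCc2ccccc2)c1)(C(C)C)C(C)C | intermediate
3 | 5-(triisopropylsilyloxy)benzene-1,3-diol | CC(C)[Si](Oc1cc(O)cc(O)c1)(C(C)C)C(C)C | intermediate
4 | [3,5-bis(methoxymethoxy)phenoxy]triisopropylsilane | COCOc1cc(OCOC)cc(O[Si](C(C)C)(C(C)C)C(C)C)c1 | intermediate
5 | geranyl bromide, (2E)-1-bromo-3,7-dimethylocta-2,6-diene | BrC/C=C(\C)CCC=C(C)C | starting material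
6 | [2,6-bis(methoxymethoxy)-4-(triisopropylsilyloxy)phenyl]lithium | [Li]c1c(OCOC)cc(O[Si](C(C)C)(C(C)C)C(C)C)cc1OCOC | intermediate (not isolated)
7 | {4-[(2E)-3,7-dimethylocta-2,6-dien-1-yl]-3,5-bis(methoxymethoxy)phenoxy}triisopropylsilane | COCOc1cc(O[Si](C(C)C)(C(C)C)C(C)C)cc(OCOC)c1C/C=C(\C)CCC=C(C)C | intermediate
8 | 4-[(2E)-3,7-dimethylocta-2,6-dien-1-yl]-3,5-bis(methoxymethoxy)phenol | COCOc1cc(O)cc(OCOC)c1C/C=C(\C)CCC=C(C)C | intermediate
9 | 4-[(2E)-3,7-dimethylocta-2,6-dien-1-yl]-2-(hydroxymethyl)-3,5-bis(methoxymethoxy)phenol (magnesium salt in the flask) | OCc1c(O)cc(OCOC)c(C/C=C(\C)CCC=C(C)C)c1OCOC | intermediate (not isolated)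
10 | 3-[(2E)-3,7-dimethylocta-2,6-dien-1-yl]-6-hydroxy-2,4-bis(methoxymethoxy)benzaldehyde | O=Cc1c(O)cc(OCOC)c(C/C=C(\C)CCC=C(C)C)c1OCOC | intermediate
11 | (±)-1-{3-[(2E)-3,7-dimethylocta-2,6-dien-1-yl]-6-hydroxy-2,4-bis(methoxymethoxy)phenyl}ethan-1-ol | CC(O)c1c(O)cc(OCOC)c(C/C=C(\C)CCC=C(C)C)c1OCOC | intermediate
12 | 1-{3-[(2E)-3,7-dimethylocta-2,6-dien-1-yl]-6-hydroxy-2,4-bis(methoxymethoxy)phenyl}ethan-1-one | CC(=O)c1c(O)cc(OCOC)c(C/C=C(\C)CCC=C(C)C)c1OCOC | intermediate
13 | isovanillin, 3-hydroxy-4-methoxybenzaldehyde | COc1ccc(C=O)cc1O | starting material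
14 | 4-methoxy-3-(methoxymethoxy)benzaldehyde | COCOc1cc(C=O)ccc1OC | intermediate
15 | (±)-1-{3-[(2E)-3,7-dimethylocta-2,6-dien-1-yl]-6-hydroxy-2,4-bis(methoxymethoxy)phenyl}-3-hydroxy-3-[4-methoxy-3-(methoxymethoxy)phenyl]propan-1-one (potassium salt in the flask) | COCOc1cc(C(O)CC(=O)c2c(O)cc(OCOC)c(C/C=C(\C)CCC=C(C)C)c2OCOC)ccc1OC | intermediate (not isolated)
16 | (2E)-1-{3-[(2E)-3,7-dimethylocta-2,6-dien-1-yl]-6-hydroxy-2,4-bis(methoxymethoxy)phenyl}-3-[4-methoxy-3-(methoxymethoxy)phenyl]prop-2-en-1-one | COCOc1cc(/C=C/C(=O)c2c(O)cc(OCOC)c(C/C=C(\C)CCC=C(C)C)c2OCOC)ccc1OC | intermediate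
17 | (±)-6-[(2E)-3,7-dimethylocta-2,6-dien-1-yl]-2-[4-methoxy-3-(methoxymethoxy)phenyl]-5,7-bis(methoxymethoxy)-2,3-dihydro-4H-chromen-4-one | COc1ccc(C2CC(=O)c3c(cc(OCOC)c(C/C=C(\C)CCC=C(C)C)c3OCOC)O2)cc1OCOC | intermediate
18 | (2S)-6-[(2E)-3,7-dimethylocta-2,6-dien-1-yl]-2-[4-methoxy-3-(methoxymethoxy)phenyl]-5,7-bis(methoxymethoxy)-2,3-dihydro-4H-chromen-4-one | COc1ccc([C@@H]2CC(=O)c3c(cc(OCOC)c(C/C=C(\C)CCC=C(C)C)c3OCOC)O2)cc1OCOC | intermediate
19 | (2S)-6-[(2E)-3,7-dimethylocta-2,6-dien-1-yl]-5,7-dihydroxy-2-(3-hydroxy-4-methoxyphenyl)-2,3-dihydro-4H-chromen-4-one | COc1ccc([C@@H]2CC(=O)c3c(cc(O)c(C/C=C(\C)CCC=C(C)C)c3O)O2)cc1O | target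

**Totals and risks**
Total step count: 13. Longest linear sequence: 12 steps (steps 1–8, then 10–13, from 3,5-bis(benzyloxy)phenol).

The three steps most likely to fail:

Step 12 (kinetic resolution). The C4 ketone is flanked by the 5-OMOM group and is electron-rich, so reduction may be slow or poorly selective. The fallback sets out from racemate 17 and resolves it physically by preparative chiral HPLC or SFC on an amylose tris(3,5-dimethylphenylcarbamate) phase (heptane/i-PrOH). The peak with the negative Cotton effect near 290 nm typical of (2S)-flavanones is collected, which comes back to the route at 18. The other peak, the (2R)-flavanone F5, is re-equilibrated through chalcone 16 with NaOAc in refluxing EtOH and returned to 17.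

Step 13 (global MOM removal). Protic acid can cyclise the geranyl group onto the neighbouring phenols. The fallback sets out from 18 and uses a non-protic exchange: TMSOTf/2,2'-bipyridyl in CH2Cl2 at 0 °C converts the three aryl MOM ethers into silyl ethers, giving the tris(trimethylsilyl) ether F6. Water/THF at rt then hydrolyses these and comes back to the route at 19.

Step 6 (magnesium-mediated ortho-formylation). It may stall or strip a MOM group. The fallback sets out from phenol 8 and introduces the formyl group by a second directed lithiation. 3,4-Dihydro-2H-pyran with PPTS in CH2Cl2 gives the THP ether 2-[4-geranyl-3,5-bis(methoxymethoxy)phenoxy]oxane F1. n-BuLi in THF at 0 °C lithiates between the OTHP and OMOM groups to the aryllithium F2, and DMF adds to give the lithium hemiaminal alkoxide F3. Aqueous NH4Cl releases the THP-protected aldehyde F4. AcOH/THF/H2O (4:2:1, 40 °C) then cleaves only the THP acetal and comes back to the route at 10.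

**Further compounds**
F1 | step 6 | 2-{4-[(2E)-3,7-dimethylocta-2,6-dien-1-yl]-3,5-bis(methoxymethoxy)phenoxy}oxane (racemic THP ether) | COCOc1cc(OC2CCCCO2)cc(OCOC)c1C/C=C(\C)CCC=C(C)C
F2 | step 6 | {3-[(2E)-3,7-dimethylocta-2,6-dien-1-yl]-2,4-bis(methoxymethoxy)-6-(oxan-2-yloxy)phenyl}lithium | [Li]c1c(OC2CCCCO2)cc(OCOC)c(C/C=C(\C)CCC=C(C)C)c1OCOC
F3 | step 6 | lithium (dimethylamino){3-[(2E)-3,7-dimethylocta-2,6-dien-1-yl]-2,4-bis(methoxymethoxy)-6-(oxan-2-yloxy)phenyl}methanolate | CN(C)C(O[Li])c1c(OC2CCCCO2)cc(OCOC)c(C/C=C(\C)CCC=C(C)C)c1OCOC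
F4 | step 6 | 3-[(2E)-3,7-dimethylocta-2,6-dien-1-yl]-2,4-bis(methoxymethoxy)-6-(oxan-2-yloxy)benzaldehyde | O=Cc1c(OC2CCCCO2)cc(OCOC)c(C/C=C(\C)CCC=C(C)C)c1OCOC
F5 | step 12 | (2R)-6-[(2E)-3,7-dimethylocta-2,6-dien-1-yl]-2-[4-methoxy-3-(methoxymethoxy)phenyl]-5,7-bis(methoxymethoxy)-2,3-dihydro-4H-chromen-4-one | COc1ccc([C@H]2CC(=O)c3c(cc(OCOC)c(C/C=C(\C)CCC=C(C)C)c3OCOC)O2)cc1OCOC
F6 | step 13 | (2S)-6-[(2E)-3,7-dimethylocta-2,6-dien-1-yl]-2-[4-methoxy-3-(trimethylsilyloxy)phenyl]-5,7-bis(trimethylsilyloxy)-2,3-dihydro-4H-chromen-4-one | COc1ccc([C@@H]2CC(=O)c3c(cc(O[Si](C)(C)C)c(C/C=C(\C)CCC=C(C)C)c3O[Si](C)(C)C)O2)cc1O[Si](C)(C)C
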